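**Retrosynthetic overview**
1. Target 9 comes from its 7,3',4'-tri-O-MOM ether 8 by acidic acetal cleavage.
2. The C6–C1'' bond of 8 comes from 6-iodide 6 (through its boronate 7) and allylic acetate 3 by palladium-catalysed allyl–aryl coupling.
3. Iodide 6 comes from commercial (2R,3R)-taxifolin 4 by tri-MOM protection and iodination ortho to the hydrogen-bonded 5-OH.
4. Key step: the C6''–O bond and its (R) centre in 3 come from geranyl acetate 1 by a new enantioselective ene-type C–O bond formation with an oxoammonium salt under chiral-anion phase transfer, followed by N–O cleavage.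
5. No ring is formed in the route: rings A, B and C and the C2/C3 centres are carried intact from taxifolin.

**Assumptions**
- (+)-(2R,3R)-Taxifolin (dihydroquercetin from larch), geranyl acetate and the oxoammonium salt are taken as cheap commercial materials.
- The sense of induction of the new step cannot be predicted; the enantiomer of the acid that delivers the (R)-alcohol is the one used.

Abbreviations: TRIP = 3,3'-bis(2,4,6-triisopropylphenyl)-1,1'-binaphthyl-2,2'-diyl hydrogen phosphate; SPhos = 2-dicyclohexylphosphino-2',6'-dimethoxybiphenyl; B2pin2 = bis(pinacolato)diboron; MOM = methoxymethyl.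

**Step 1**
Reactants: 1 geranyl acetate
Product: 3 (2E,6R)-6-hydroxy-3,7-dimethylocta-2,7-dien-1-yl acetate, via allylic alkoxyamine 2 (not isolated)
Conditions: 4-acetamido-2,2,6,6-tetramethyl-1-oxopiperidinium BF4 (1.1 equiv), TRIP (10 mol%, whichever enantiomer leads to the 6R product), Na2CO3, toluene, −20 °C; filter; then Zn, AcOH/THF/H2O, 40 °C
Reagents that add atoms: 4-acetamido-2,2,6,6-tetramethyl-1-oxopiperidinium tetrafluoroborate, CC(=O)NC1CC(C)(C)[N+](=O)C(C)(C)C1.F[B-](F)(F)F (its oxygen becomes the C6 hydroxyl oxygen; the whole aminoxyl unit is present in 2)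
Why: Proposed new method: an enantioselective oxoammonium ene-type oxygenation — the insoluble oxoammonium salt enters toluene only as its ion pair with the chiral phosphate; its N=O+ oxygen attacks C6 of the more electron-rich terminal alkene (the 2,3-alkene is deactivated by the allylic acetoxy group) while charge builds at tertiary C7 and the phosphate removes a C8 methyl proton in a cyclic ene-like transition state, so the C6–O bond, the exocyclic 7,8-alkene and the C6 configuration arise in one catalyst-bound event in which the 3,3'-aryl walls of the phosphate select the alkene face (intended R); Zn/AcOH then cleaves the N–O bond without touching C6; the closest known reactions are the racemic ene-like addition of this oxoammonium salt to trisubstituted alkenes (same regiochemistry, with Zn/AcOH N–O cleavage) and chiral-anion phase-transfer catalysis of oxoammonium oxidations, whose combination into an enantioselective C–O bond-forming ene reaction is unprecedented.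

**Step 2**
Reactants: 4 (+)-(2R,3R)-taxifolin
Product: 5 (2R,3R)-2-[3,4-bis(methoxymethoxy)phenyl]-3,5-dihydroxy-7-(methoxymethoxy)chroman-4-one
Conditions: MOMCl (3.3 equiv), iPr2NEt, CH2Cl2/DMF, 0 °C → rt
Reagents that add atoms: chloromethyl methyl ether (MOMCl), COCCl
Why: Williamson-type O-alkylation of the three most acidic phenols (7, 4', 3') leaves the chelated 5-OH and the hindered secondary 3-OH free, and the hindered amine base at or below room temperature does not enolise C3, so the (2R,3R) centres are untouched.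

**Step 3**
Reactants: 5 tri-O-MOM-taxifolin
Product: 6 (2R,3R)-2-[3,4-bis(methoxymethoxy)phenyl]-3,5-dihydroxy-6-iodo-7-(methoxymethoxy)chroman-4-one
Conditions: NIS (1.0 equiv), DMF, 0 °C → rt, dark
Reagents that add atoms: N-iodosuccinimide, O=C1CCC(=O)N1I
Why: Electrophilic aromatic iodination of the phloroglucinol-type ring A goes ortho to the free, hydrogen-bonded 5-OH (C6) and not to C8, the established pattern for 5-hydroxy-7-alkoxyflavonoids, while the bis-MOM ring B is far less activated; no stereocentre is involved.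

**Step 4**
Reactants: 6 the 6-iodide; 3 (2E,6R)-6-hydroxy-3,7-dimethylocta-2,7-dien-1-yl acetate
Product: 8 (2R,3R)-2-[3,4-bis(methoxymethoxy)phenyl]-3,5-dihydroxy-6-[(2E,6R)-6-hydroxy-3,7-dimethylocta-2,7-dien-1-yl]-7-(methoxymethoxy)chroman-4-one, via 6-boryl pinacol ester 7 (not isolated)
Conditions: B2pin2 (1.1 equiv), Pd(OAc)2/SPhos, KOAc, dioxane, 80 °C; then 3 (1.3 equiv), K3PO4, H2O (5 equiv), 50 °C
Reagents that add atoms: bis(pinacolato)diboron, CC1(C)OB(OC1(C)C)B1OC(C)(C)C(C)(C)O1 (gives the boryl group of 7; no atom of it remains in 8)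
Why: Miyaura borylation followed in the same flask by a Suzuki–Miyaura-type allyl–aryl coupling, in which zerovalent palladium ionises only the primary allylic acetate of 3 to a π-allyl complex and the aryl group is delivered to the unsubstituted allyl terminus, giving the linear product with the E-alkene retained (E/Z exchange would need an unfavourable tertiary σ-allyl), the free secondary allylic alcohol is not ionised, any O-allylation of the 5-phenoxide is reversible, and no stereocentre is touched.

**Step 5**
Reactants: 8 the tri-O-MOM ether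
Product: 9 (2R,3R)-2-(3,4-dihydroxyphenyl)-3,5,7-trihydroxy-6-[(2E,6R)-6-hydroxy-3,7-dimethylocta-2,7-dien-1-yl]chroman-4-one (CNP0280079.1)
Conditions: 1 M HCl in MeOH, 30 °C
Reagents that add atoms: none
Why: Acid-catalysed acetal exchange (methanolysis) removes the three aryl MOM ethers, and dilute acid near room temperature is intended to leave the flavanonol centres, the trisubstituted alkene and the secondary allylic alcohol unchanged.

**Compound list**
1 | geranyl acetate, (2E)-3,7-dimethylocta-2,6-dien-1-yl acetate | CC(C)=CCC/C(C)=C/COC(C)=O | starting material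
2 | (2E,6R)-6-[(4-acetamido-2,2,6,6-tetramethylpiperidin-1-yl)oxy]-3,7-dimethylocta-2,7-dien-1-yl acetate | C=C(C)[C@H](ON1C(C)(C)CC(NC(C)=O)CC1(C)C)CC/C(C)=C/COC(C)=O | intermediate
3 | (2E,6R)-6-hydroxy-3,7-dimethylocta-2,7-dien-1-yl acetate | C=C(C)[C@H](O)CC/C(C)=C/COC(C)=O | intermediate
4 | (+)-(2R,3R)-taxifolin (dihydroquercetin) | Oc1cc2c(c(O)c1)C(=O)[C@H](O)[C@@H](c1ccc(O)c(O)c1)O2 | starting material
5 | 7,3',4'-tri-O-MOM-(2R,3R)-taxifolin | COCOc1cc2c(c(O)c1)C(=O)[C@H](O)[C@@H](c1ccc(OCOC)c(OCOC)c1)O2 | intermediate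
6 | 6-iodo-7,3',4'-tri-O-MOM-(2R,3R)-taxifolin | COCOc1cc2c(c(O)c1I)C(=O)[C@H](O)[C@@H](c1ccc(OCOC)c(OCOC)c1)O2 | intermediate
7 | 6-(4,4,5,5-tetramethyl-1,3,2-dioxaborolan-2-yl)-7,3',4'-tri-O-MOM-(2R,3R)-taxifolin | COCOc1cc2c(c(O)c1B1OC(C)(C)C(C)(C)O1)C(=O)[C@H](O)[C@@H](c1ccc(OCOC)c(OCOC)c1)O2 | intermediate
8 | 7,3',4'-tri-O-MOM ether of the target | C=C(C)[C@H](O)CC/C(C)=C/Cc1c(OCOC)cc2c(c1O)C(=O)[C@H](O)[C@@H](c1ccc(OCOC)c(OCOC)c1)O2 | intermediate
9 | (2R,3R)-2-(3,4-dihydroxyphenyl)-3,5,7-trihydroxy-6-[(2E,6R)-6-hydroxy-3,7-dimethylocta-2,7-dien-1-yl]chroman-4-one | C=C(C)[C@H](O)CC/C(C)=C/Cc1c(O)cc2c(c1O)C(=O)[C@H](O)[C@@H](c1ccc(O)c(O)c1)O2 | target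

**Step count and risks**
Total steps: 5. Longest linear sequence: 4 (4 → 5 → 6 → 8 → 9); the side-chain arm 1 → 3 is one step.

The three steps most likely to fail are steps 1, 4 and 5.

Step 1 is the new reaction; the risks are low enantioselectivity and incomplete selectivity for the terminal alkene. Because the taxifolin core is enantiopure, the minor enantiomer of 3 shows up after step 4 as a diastereomer and can be removed there. The fallback uses known chemistry, sets out from 1 and comes back at 3. Shi epoxidation of 1 (D-fructose-derived Shi ketone, Oxone, K2CO3 buffer, MeCN/dimethoxymethane/H2O, 0 °C) epoxidises the 6,7-alkene, which is remote from the acetoxy group, and gives (2E,6R)-6,7-epoxy-3,7-dimethyloct-2-en-1-yl acetate F1 (the mirror-image ketone is used if the sense proves opposite). Al(OiPr)3 in toluene at reflux then removes a methyl proton and opens the C7–O bond, giving 3 with the C6 configuration untouched.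

Step 4 can fail at three points. Borylation of the di-ortho-substituted, electron-rich iodide may give protodeiodination (this returns 5, which is recycled). Boronate 7 may protodeboronate. Warm phosphate may erode the base-sensitive flavanonol ring C. The fallback sets out from 6 and comes back at 8 and abandons the boron/base manifold. Me3SnSnMe3 with Pd(PPh3)4 in toluene at 90 °C gives 6-(trimethylstannyl)-7,3',4'-tri-O-MOM-(2R,3R)-taxifolin F2, which is isolated. F2 is then coupled with 3 under base-free conditions (Pd(dba)2, LiCl, DMF, rt to 40 °C). This aryl stannane/allylic acetate coupling is known to join at the primary carbon with retention of alkene geometry.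

Step 5 exposes the finished side chain to acid. The risks are chroman formation by attack of the 5-OH or 7-OH on the protonated 2'',3''-alkene, and ionisation of the allylic alcohol. The fallback changes the protecting-group class so that the last step is near-neutral; it sets out from 4 and comes back at 9. TBSCl/imidazole in DMF gives 7,3',4'-tri-O-TBS-(2R,3R)-taxifolin F3. NIS gives 6-iodo-7,3',4'-tri-O-TBS-(2R,3R)-taxifolin F4. The borylation/allylation of step 4 with 3 then passes through 6-boryl-7,3',4'-tri-O-TBS-(2R,3R)-taxifolin F5 (not isolated) to the 7,3',4'-tri-O-TBS ether of the target F6. Partial silyl loss in this coupling is harmless because the crude is desilylated directly with Et3N·3HF in THF at 0 °C to give 9.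

**Further compounds**
F1 | step 1 | (2E,6R)-6,7-epoxy-3,7-dimethyloct-2-en-1-yl acetate | CC1(C)O[C@@H]1CC/C(C)=C/COC(C)=O
F2 | step 4 | 6-(trimethylstannyl)-7,3',4'-tri-O-MOM-(2R,3R)-taxifolin | COCOc1cc2c(c(O)c1[Sn](C)(C)C)C(=O)[C@H](O)[C@@H](c1ccc(OCOC)c(OCOC)c1)O2
F3 | step 5 | 7,3',4'-tri-O-TBS-(2R,3R)-taxifolin | CC(C)(C)[Si](C)(C)Oc1cc2c(c(O)c1)C(=O)[C@H](O)[C@@H](c1ccc(O[Si](C)(C)C(C)(C)C)c(O[Si](C)(C)C(C)(C)C)c1)O2
F4 | step 5 | 6-iodo-7,3',4'-tri-O-TBS-(2R,3R)-taxifolin | CC(C)(C)[Si](C)(C)Oc1cc2c(c(O)c1I)C(=O)[C@H](O)[C@@H](c1ccc(O[Si](C)(C)C(C)(C)C)c(O[Si](C)(C)C(C)(C)C)c1)O2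
F5 | step 5 | 6-(4,4,5,5-tetramethyl-1,3,2-dioxaborolan-2-yl)-7,3',4'-tri-O-TBS-(2R,3R)-taxifolin | CC(C)(C)[Si](C)(C)Oc1cc2c(c(O)c1B1OC(C)(C)C(C)(C)O1)C(=O)[C@H](O)[C@@H](c1ccc(O[Si](C)(C)C(C)(C)C)c(O[Si](C)(C)C(C)(C)C)c1)O2
F6 | step 5 | 7,3',4'-tri-O-TBS ether of the target | C=C(C)[C@H](O)CC/C(C)=C/Cc1c(O[Si](C)(C)C(C)(C)C)cc2c(c1O)C(=O)[C@H](O)[C@@H](c1ccc(O[Si](C)(C)C(C)(C)C)c(O[Si](C)(C)C(C)(C)C)c1)O2
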